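In the elm run the starting material has nearly stopped falling, at 26.3% after 4.00 min and 24.5% after 10.0 min, so I ask whether the two new flasks, where starting material and partner give target, also end on such a stall.

| flask | starting material | partner | temperature | remark | time |
|---|---|---|---|---|---|
| alder | 0.30 M | 1 equiv | 75 °C | run made earlier |  |
| elm | 0.35 M | 1 equiv | 95 °C | run made earlier |  |
| Thursday's | 0.40 M | 1.00 equiv |  | at 80 °C until 12 min, from then on at 110 °C | 25 min |
| Monday's | 0.25 M | 1.00 equiv |  | at 110 °C throughout | 6.0 min |

| run | time / min | target / % | starting material / % |
|---|---|---|---|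
| alder | 4.00 | 2.0 | 69.5 |
| alder | 8.00 | 3.2 | 56.7 |
| alder | 12.0 | 6.9 | 49.7 |
| alder | 20.0 | 10.1 | 42.0 |
| elm | 0.667 | 2.2 | 63.3 |
| elm | 1.33 | 4.4 | 43.9 |
| elm | 4.00 | 10.3 | 26.3 |
| elm | 10.0 | 13.5 | 24.5 |

(readings scatter by 1 percentage point)

- the analysis behind the earlier runs scatters by 1 percentage point, standard deviation
- where the amount of starting material changes, what is given in equivalents or mol% on it follows

- the winner by amount of target, in percent of the starting material charged; "neither" if no more than 2 percentage points parts them (Thursday's / Monday's / neither)
- how much target is there at the end, in percent of the starting material charged: Thursday's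
- how much target is there at the end, in percent of the starting material charged: Monday's

I reckon in powers of ten. Treating each run's first reading as a first-order fall, alder gives 0.0910 min⁻¹ at 75 °C and elm gives 0.686 min⁻¹ at 95 °C, so the rate gains one power of ten per 22.8 K. Carried along that line, the rate is 0.151 min⁻¹ at 80 °C and 3.12 min⁻¹ at 110 °C. Rate times time makes a clock. Elm's last reading stands at 6.86, Monday's flask reaches 18.7 and Thursday's reaches 42.4, both further than elm, so I expect both to end on the stall.

Elm's last target reading over its charge gives 0.386 M⁻¹, and this I carry: the plateau constant, target at the stall as a fraction of the charge, per molar of [starting material] charged. I assume it holds between flasks at the same equivalents of partner, with temperature set aside, taking target to need a meeting of two species while the clock runs first order. So I commit to 15.4% for Thursday's and 9.64% for Monday's, and Thursday's wins beyond the margin.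

The weak link is the rate at 110 °C, drawn from single first readings. I reforge it from depth: alder at 20.0 min reads 42.0% and elm at 1.33 min reads 43.9%, nearly the same, and those times give one power of ten per 17.0 K. Monday's clock then reads 31.4, further on, so my figures stand.

The forecast also names Thursday's, but with higher figures than mine: 22% for Thursday's and 14% for Monday's, its Thursday's figure counting “about 1.2%/min for 13 min through the reservoir”.

The flask gives Thursday's: 12.5% for Thursday's and 7.78% for Monday's.

    starting material ⇌ open intermediate (K = 0.760, k = 0.00260 s⁻¹, Ea = 102 kJ mol⁻¹, ΔH = 60.0 kJ mol⁻¹)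
    partner → second intermediate (k = 0.0190 s⁻¹, Ea = 102 kJ mol⁻¹)
    open intermediate + second intermediate → target (k = 0.00310 M⁻¹ s⁻¹, Ea = 68.0 kJ mol⁻¹)
    starting material + second intermediate → side product A (k = 0.00330 M⁻¹ s⁻¹, Ea = 81.0 kJ mol⁻¹)
    target → over-reaction product (k = 1.70 × 10⁻⁶ s⁻¹, Ea = 122 kJ mol⁻¹)
    second intermediate → side product B (k = 0.00120 s⁻¹, Ea = 112 kJ mol⁻¹)
    (constants at 80 °C)

In Monday's flask target reads 7.77% at 3.00 min and 7.78% at 6.00 min, with partner, the limiting reagent, at 0% already at the earlier time. Divided by its charge, Thursday's target at the end gives a plateau constant of 0.312 M⁻¹, and Monday's gives 0.311 M⁻¹.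

(Readings and results stem from a simulated flask on assumed constants; scatter was added.)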